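## Retrosynthetic overview

1. Rings B (ten-membered) and C (butenolide) close together in the last step: intramolecular Nozaki–Hiyama–Kishi addition of a C8 enol triflate to a C7 enal, then lactonisation onto the cis ester.
2. Side arms: C4–C5 by hydroboration/B-alkyl Suzuki coupling with (Z)-3-iodobut-2-en-1-ol (fixes 5Z); C8–C17–C19 by Roskamp homologation of a C8 aldehyde.
3. Key step: Claisen rearrangement of the C12 allyl vinyl ether forms C9–C10 and sets C10; the C12 alcohol comes from epoxidation/Wharton transposition of the carvone enone, and C13=O from allylic oxidation afterwards.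
4. C1, C2 and C14 come from (R)-carvone: α'-formylation and methylation anti to isopropenyl, Criegee rearrangement (isopropenyl → OAc with retention), chelation-controlled vinyl addition, tigloylation.
5. Ring order: ring A (bought as carvone) → rings B and C (final step).

Assumption: briarane numbering of the target is used for every intermediate (ring A = C1, C10–C14; C15 on C1; C20 on C11; chain C2–C9; C16 on C5; C17–C19 with methyl C18 on C17 and lactone carbonyl C19); the target is (1R,2S,5Z,7R,10R,14S) and the SMILES strings define configuration.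

## Route

Step 1
Reactants: 1 (R)-(−)-carvone
Product: 2 (5S)-6-(hydroxymethylidene)-2-methyl-5-(prop-1-en-2-yl)cyclohex-2-en-1-one
Conditions: NaH, HCO2Et, cat. EtOH, THF, 0 °C → rt; aq. HCl work-up
Reagents that add atoms: ethyl formate `CCOC=O`
Why: Crossed Claisen condensation (formylation) at the only enolisable α'-position installs C2 as a chelated hydroxymethylene group without touching the carvone stereocentre (future C14).

Step 2
Reactants: 2 (5S)-6-(hydroxymethylidene)-2-methyl-5-(prop-1-en-2-yl)cyclohex-2-en-1-one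
Product: 3 (1S,6S)-1,3-dimethyl-2-oxo-6-(prop-1-en-2-yl)cyclohex-3-ene-1-carbaldehyde
Conditions: MeI, K2CO3, acetone, reflux
Reagents that add atoms: iodomethane `CI`
Why: C-alkylation of the formyl ketone enolate occurs anti to the neighbouring isopropenyl group, which sets the quaternary centre C1 with Me-15 trans to the C14 substituent.

Step 3
Reactants: 3 (1S,6S)-1,3-dimethyl-2-oxo-6-(prop-1-en-2-yl)cyclohex-3-ene-1-carbaldehyde
Product: 5 (1R,2S)-2-formyl-2,4-dimethyl-3-oxocyclohex-4-en-1-yl acetate, via methoxy hydroperoxide 4 (not isolated)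
Conditions: O3, CH2Cl2/MeOH, −78 °C; then Ac2O, Et3N, cat. DMAP, 0 °C → rt
Reagents that add atoms: ozone `[O-][O+]=O`; methanol `CO`
Why: Ozonolysis of the only electron-rich alkene followed by Criegee rearrangement of the peracetylated methoxy hydroperoxide moves C14 from carbon to oxygen with retention, the former isopropenyl C(CH3) becoming the acetyl group of 14-OAc.

Step 4
Reactants: 5 (1R,2S)-2-formyl-2,4-dimethyl-3-oxocyclohex-4-en-1-yl acetate
Product: 6 (1R,2R)-2-[(1S)-1-hydroxyprop-2-en-1-yl]-2,4-dimethyl-3-oxocyclohex-4-en-1-yl acetate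
Conditions: MgBr2·OEt2, CH2Cl2, −78 °C; then CH2=CHMgBr (THF), −78 °C; cold aqueous quench
Reagents that add atoms: vinylmagnesium bromide `C=C[Mg]Br`
Why: Chelation-controlled Grignard addition to the aldehyde (magnesium bridging the aldehyde and C10 ketone oxygens) takes place from the Me-15 face, away from the ring carbon C14, and gives the (2S) carbinol while the hindered ketone and the acetate are left alone.

Step 5
Reactants: 6 (1R,2R)-2-[(1S)-1-hydroxyprop-2-en-1-yl]-2,4-dimethyl-3-oxocyclohex-4-en-1-yl acetate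
Product: 7 (1S)-1-[(1S,6R)-6-acetoxy-1,3-dimethyl-2-oxocyclohex-3-en-1-yl]prop-2-en-1-yl (E)-2-methylbut-2-enoate
Conditions: tigloyl chloride, Et3N, DMAP, CH2Cl2, 0 °C → rt
Reagents that add atoms: tigloyl chloride `C/C=C(\C)C(Cl)=O`
Why: DMAP-catalysed acylation installs the final C2 tiglate early, and because C1 is quaternary the β-acyloxy ketone cannot eliminate.

Step 6
Reactants: 7 (1S)-1-[(1S,6R)-6-acetoxy-1,3-dimethyl-2-oxocyclohex-3-en-1-yl]prop-2-en-1-yl (E)-2-methylbut-2-enoate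
Product: 8 11,12-epoxy ketone of 7 (epoxide oxygen anti to 14-OAc and syn to Me-15)
Conditions: t-BuOOH (decane), cat. benzyltrimethylammonium hydroxide (Triton B), THF, 0 °C
Reagents that add atoms: tert-butyl hydroperoxide `CC(C)(C)OO`
Why: Weitz–Scheffer nucleophilic epoxidation of the enone proceeds by attack at C12 on the face anti to 14-OAc and to the C1 side arm (as carvone itself is attacked anti to its C5 substituent), fixing the C12–O configuration that is later relayed to C10.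

Step 7
Reactants: 8 11,12-epoxy ketone of 7 (epoxide oxygen anti to 14-OAc and syn to Me-15)
Product: 9 transposed allylic alcohol (10,11-ene; 12-OH anti to 14-OAc; 2-OTig and 14-OAc kept)
Conditions: N2H4·H2O, cat. AcOH, MeOH, 0 °C → rt
Reagents that add atoms: none
Why: Wharton transposition of the epoxy hydrazone expels N2 and gives the C10=C11 alkene with the C12–O bond and its configuration retained.

Step 8
Reactants: 9 transposed allylic alcohol (10,11-ene; 12-OH anti to 14-OAc; 2-OTig and 14-OAc kept)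
Product: 11 C8 aldehyde (CH2CHO on C10 syn to Me-15 and anti to 14-OAc; 11,12-ene), via allyl vinyl ether 10 (not isolated)
Conditions: vinyl acetate, [Ir(cod)Cl]2 (1 mol %), Na2CO3 (0.6 equiv), toluene, 100 °C; then 150 °C (sealed tube)
Reagents that add atoms: vinyl acetate `C=COC(C)=O`
Why: Iridium-catalysed transfer vinylation followed by a thermal [3,3]-sigmatropic Claisen rearrangement forms the C9–C10 bond suprafacially on the face that carried the C12 oxygen, which sets C10 (C9 syn to Me-15, H-10 syn to the C2 arm) and regenerates the C11=C12 alkene.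

Step 9
Reactants: 12 ethyl 2-methyl-3-oxobutanoate
Product: 13 ethyl 2-diazopropanoate
Conditions: 4-acetamidobenzenesulfonyl azide, DBU, MeCN, 0 °C → rt
Reagents that add atoms: 4-acetamidobenzenesulfonyl azide `CC(=O)Nc1ccc(cc1)S(=O)(=O)N=[N+]=[N-]`
Why: Deacylative Regitz diazo transfer to the α-substituted β-keto ester gives the diazo ester with loss of the acetyl group to the sulfonamide.

Step 10
Reactants: 11 C8 aldehyde (CH2CHO on C10 syn to Me-15 and anti to 14-OAc; 11,12-ene); 13 ethyl 2-diazopropanoate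
Product: 14 β-keto ester (C10–CH2–CO–CH(CH3)–CO2Et; C17 epimers)
Conditions: SnCl2 (10 mol %), CH2Cl2, rt
Reagents that add atoms: none
Why: Roskamp homologation (Lewis-acid-promoted addition of the diazo ester to the aldehyde, 1,2-hydride shift and loss of N2) gives the β-keto ester carrying C17, C18 and C19 under conditions that spare both esters.

Step 11
Reactants: 14 β-keto ester (C10–CH2–CO–CH(CH3)–CO2Et; C17 epimers)
Product: 15 ring-A enone β-keto ester (13-oxo-11-ene; 14-OAc)
Conditions: CrO3, 3,5-dimethylpyrazole, CH2Cl2, −20 °C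
Reagents that add atoms: chromium trioxide `O=[Cr](=O)=O`
Why: Chromium-mediated allylic oxidation (Salmond conditions) converts C13, the only ring CH2 flanking the trisubstituted C11=C12 alkene, into the enone carbonyl while the deactivated vinyl and enoate alkenes and the C14 stereocentre are left alone.

Step 12
Reactants: 16 but-2-yn-1-ol
Product: 18 (Z)-3-iodobut-2-en-1-ol, via cyclic vinylalanate 17 (not isolated)
Conditions: NaAlH2(OCH2CH2OMe)2 (Red-Al), THF, 0 °C → rt; then I2, −78 °C → 0 °C; aqueous work-up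
Reagents that add atoms: iodine `II`
Why: Hydroxyl-directed trans-hydroalumination of the propargylic alcohol and iodinolysis of the C–Al bond with retention give the Z vinyl iodide that later fixes the C5=C6 geometry.

Step 13
Reactants: 15 ring-A enone β-keto ester (13-oxo-11-ene; 14-OAc); 18 (Z)-3-iodobut-2-en-1-ol
Product: 20 (5Z)-allylic alcohol (C2–C7 chain complete; 7-OH), via B-alkyl-9-BBN adduct 19 (not isolated)
Conditions: 9-BBN (1.1 equiv), THF, 0 °C → rt; then 18, Pd(dppf)Cl2 (5 mol %), AsPh3, aq. K3PO4, DMF, rt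
Reagents that add atoms: none
Why: Anti-Markovnikov hydroboration of the terminal vinyl group (much faster than carbonyl reduction by 9-BBN) and B-alkyl Suzuki–Miyaura coupling with retention of the iodide geometry join C4 to C5 and deliver the Z trisubstituted alkene.

Step 14
Reactants: 20 (5Z)-allylic alcohol (C2–C7 chain complete; 7-OH)
Product: 21 (5Z)-enal (C7 aldehyde)
Conditions: MnO2, CH2Cl2, rt
Reagents that add atoms: none
Why: MnO2 oxidation is selective for the allylic alcohol and gives the Z enal without touching the β-keto ester or isomerising the alkene.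

Step 15
Reactants: 21 (5Z)-enal (C7 aldehyde)
Product: 23 (Z)-enol triflate (8-OTf cis to CO2Et), via sodium enolate 22 (not isolated)
Conditions: NaH (1.0 equiv), THF, 0 °C; then PhNTf2, 0 °C → rt
Reagents that add atoms: N-phenylbis(trifluoromethanesulfonimide) `O=S(=O)(N(c1ccccc1)S(=O)(=O)C(F)(F)F)C(F)(F)F`
Why: O-Triflation of the chelated sodium Z-enolate of the β-keto ester (the most acidic site by far) gives the Z enol triflate, so that the carbon introduced at C8 will sit cis to the ester C19.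

Step 16
Reactants: 23 (Z)-enol triflate (8-OTf cis to CO2Et)
Product: 25 CNP0218548.3 (target), via hydroxy ester 24 (not isolated)
Conditions: CrCl2 (10 equiv), NiCl2 (5 mol %), DMF, rt, 2 mM (syringe pump); aqueous work-up, then cat. PPTS, CH2Cl2, rt
Reagents that add atoms: none
Why: Intramolecular Nozaki–Hiyama–Kishi alkenylation of the aldehyde closes the ten-membered ring at C7–C8 and the C7 alkoxide lactonises onto the cis ester to form the butenolide, with C7 set by the existing stereocentres through the trans-fused macrocyclic transition state (expected 7R, not proven).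

## Compound list

1 | (R)-(−)-carvone | `O=C1C(C)=CC[C@@H](C(C)=C)C1` | starting material
2 | (5S)-6-(hydroxymethylidene)-2-methyl-5-(prop-1-en-2-yl)cyclohex-2-en-1-one | `O=C1C(C)=CC[C@@H](C(C)=C)/C1=C/O` | intermediate
3 | (1S,6S)-1,3-dimethyl-2-oxo-6-(prop-1-en-2-yl)cyclohex-3-ene-1-carbaldehyde | `O=C1C(C)=CC[C@@H](C(C)=C)[C@@]1(C)C=O` | intermediate
4 | methoxy hydroperoxide [6-(1-hydroperoxy-1-methoxyethyl) analogue of 3] | `O=C1C(C)=CC[C@@H](C(C)(OC)OO)[C@@]1(C)C=O` | intermediate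
5 | (1R,2S)-2-formyl-2,4-dimethyl-3-oxocyclohex-4-en-1-yl acetate | `O=C1C(C)=CC[C@@H](OC(C)=O)[C@@]1(C)C=O` | intermediate
6 | (1R,2R)-2-[(1S)-1-hydroxyprop-2-en-1-yl]-2,4-dimethyl-3-oxocyclohex-4-en-1-yl acetate | `O=C1C(C)=CC[C@@H](OC(C)=O)[C@@]1(C)[C@@H](O)C=C` | intermediate
7 | (1S)-1-[(1S,6R)-6-acetoxy-1,3-dimethyl-2-oxocyclohex-3-en-1-yl]prop-2-en-1-yl (E)-2-methylbut-2-enoate | `O=C1C(C)=CC[C@@H](OC(C)=O)[C@@]1(C)[C@@H](OC(=O)/C(C)=C/C)C=C` | intermediate
8 | 11,12-epoxy ketone of 7 (epoxide oxygen anti to 14-OAc and syn to Me-15) | `O=C1[C@]2(C)O[C@@H]2C[C@@H](OC(C)=O)[C@@]1(C)[C@@H](OC(=O)/C(C)=C/C)C=C` | intermediate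
9 | transposed allylic alcohol (10,11-ene; 12-OH anti to 14-OAc; 2-OTig and 14-OAc kept) | `C1=C(C)[C@H](O)C[C@@H](OC(C)=O)[C@@]1(C)[C@@H](OC(=O)/C(C)=C/C)C=C` | intermediate
10 | allyl vinyl ether (12-O-vinyl ether of 9) | `C1=C(C)[C@H](OC=C)C[C@@H](OC(C)=O)[C@@]1(C)[C@@H](OC(=O)/C(C)=C/C)C=C` | intermediate
11 | C8 aldehyde (CH2CHO on C10 syn to Me-15 and anti to 14-OAc; 11,12-ene) | `[C@@H]1(CC=O)C(C)=CC[C@@H](OC(C)=O)[C@@]1(C)[C@@H](OC(=O)/C(C)=C/C)C=C` | intermediate
12 | ethyl 2-methyl-3-oxobutanoate | `CCOC(=O)C(C)C(C)=O` | starting material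
13 | ethyl 2-diazopropanoate | `CCOC(=O)C(C)=[N+]=[N-]` | intermediate
14 | β-keto ester (C10–CH2–CO–CH(CH3)–CO2Et; C17 epimers) | `[C@@H]1(CC(=O)C(C)C(=O)OCC)C(C)=CC[C@@H](OC(C)=O)[C@@]1(C)[C@@H](OC(=O)/C(C)=C/C)C=C` | intermediate
15 | ring-A enone β-keto ester (13-oxo-11-ene; 14-OAc) | `[C@@H]1(CC(=O)C(C)C(=O)OCC)C(C)=CC(=O)[C@@H](OC(C)=O)[C@@]1(C)[C@@H](OC(=O)/C(C)=C/C)C=C` | intermediate
16 | but-2-yn-1-ol | `CC#CCO` | starting material
17 | cyclic vinylalanate (sodium salt) | `CC1=CCO[Al-]1(OCCOC)OCCOC.[Na+]` | intermediate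
18 | (Z)-3-iodobut-2-en-1-ol | `C/C(I)=C/CO` | intermediate
19 | B-alkyl-9-BBN adduct of 15 (boron on C4) | `[C@@H]1(CC(=O)C(C)C(=O)OCC)C(C)=CC(=O)[C@@H](OC(C)=O)[C@@]1(C)[C@@H](OC(=O)/C(C)=C/C)CCB1C2CCCC1CCC2` | intermediate
20 | (5Z)-allylic alcohol (C2–C7 chain complete; 7-OH) | `[C@@H]1(CC(=O)C(C)C(=O)OCC)C(C)=CC(=O)[C@@H](OC(C)=O)[C@@]1(C)[C@@H](OC(=O)/C(C)=C/C)CC/C(C)=C\CO` | intermediate
21 | (5Z)-enal (C7 aldehyde) | `[C@@H]1(CC(=O)C(C)C(=O)OCC)C(C)=CC(=O)[C@@H](OC(C)=O)[C@@]1(C)[C@@H](OC(=O)/C(C)=C/C)CC/C(C)=C\C=O` | intermediate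
22 | sodium enolate of 21 (Z; chelated) | `[C@@H]1(C/C([O-])=C(\C)C(=O)OCC)C(C)=CC(=O)[C@@H](OC(C)=O)[C@@]1(C)[C@@H](OC(=O)/C(C)=C/C)CC/C(C)=C\C=O.[Na+]` | intermediate
23 | (Z)-enol triflate (8-OTf cis to CO2Et) | `[C@@H]1(C/C(OS(=O)(=O)C(F)(F)F)=C(\C)C(=O)OCC)C(C)=CC(=O)[C@@H](OC(C)=O)[C@@]1(C)[C@@H](OC(=O)/C(C)=C/C)CC/C(C)=C\C=O` | intermediate
24 | hydroxy ester (ten-membered ring closed; 7R-OH; ethyl ester on C17) | `C/C=C(\C)C(=O)O[C@H]1CC/C(C)=C\[C@@H](O)/C(=C(/C)C(=O)OCC)C[C@@H]2C(C)=CC(=O)[C@@H](OC(C)=O)[C@@]12C` | intermediate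
25 | CNP0218548.3: (1R,2S,5Z,7R,10R,14S)-14-acetoxy-13-oxo-2-tigloyloxybriara-5,8(17),11-triene 7,19-lactone | `C/C=C(\C)C(=O)O[C@H]1CC/C(C)=C\[C@H]2OC(=O)C(C)=C2C[C@@H]2C(C)=CC(=O)[C@@H](OC(C)=O)[C@@]12C` | target

## Step count and weak points

Total steps: 16. Longest linear sequence: 14 (steps 1–8, 10, 11, 13–16, from (R)-carvone).

**Step 7 (Wharton transposition).** Hydrazone formation at a ketone flanked by the quaternary C1 may be slow enough for hydrazine to attack the acetate or tiglate. The fallback sets out from 8 and comes back at 9. Luche reduction (NaBH4, CeCl3·7H2O, MeOH, −40 °C) of the C10 ketone gives the epoxy alcohol F1 (either C10 epimer serves). Heating with 1,1'-thiocarbonyldiimidazole and DMAP in 1,2-dichloroethane gives the imidazolylthiocarbonate F2. Bu3SnH with cat. AIBN (benzene, 80 °C) then generates the C10 radical, which opens the epoxide (Barton-type radical fragmentation) to the same allylic alcohol 9, with the C12–O configuration untouched.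

**Step 13 (hydroboration/B-alkyl Suzuki).** 9-BBN must hydroborate the vinyl group before it reduces the enone or the C8 ketone, and the aqueous base must not harm the α-acetoxy enone. The fallback sets out from 14 (no enone yet) and comes back at 20. Hydroboration of 14 with 9-BBN gives the borane F3, which NaBO3·4H2O oxidises to the primary alcohol F4. I2, PPh3 and imidazole give the primary iodide F5. Allylic oxidation as in step 11 (CrO3, 3,5-dimethylpyrazole) gives the enone iodide F6. Zn dust with LiCl in THF gives the alkylzinc iodide F7, which is coupled under neutral Negishi conditions (Pd(dppf)Cl2, slow addition) with 18 to give 20.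

**Step 16 (Nozaki–Hiyama–Kishi macrocyclisation).** A tetrasubstituted enol triflate must close a ten-membered ring, and the C7 configuration rests on substrate control alone. The fallback sets out from 11 and comes back at 25; it replaces the alkenyl–chromium closure by a chromium-mediated allylation, the more reactive nucleophile commonly used to close lactone-bearing carbocycles. Morita–Baylis–Hillman reaction of 11 with methyl acrylate (DABCO) gives the hydroxy acrylate F8, and TBSOTf with 2,6-lutidine gives the silyl ether F9. Allylic oxidation as in step 11 gives the enone F10. Hydroboration with 9-BBN gives the borane F11, and Suzuki coupling with 18 as in step 13 gives the allylic alcohol F12. MnO2 gives the enal F13, and HF·pyridine frees the hydroxy acrylate F14. NBS with Me2S converts it, with allylic transposition, into the (Z)-2-(bromomethyl)enoate F15. CrCl2 in THF at high dilution effects intramolecular Nozaki–Hiyama allylation (C8 attacks the C7 aldehyde) and lactonisation to the α-methylene lactone F16. DBU (toluene, 60 °C) moves the exocyclic double bond into the ring to give 25.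

## Further compounds

F1 | step 7 | epoxy alcohol (10-OH; C10 epimers) | `OC1[C@]2(C)O[C@@H]2C[C@@H](OC(C)=O)[C@@]1(C)[C@@H](OC(=O)/C(C)=C/C)C=C`
F2 | step 7 | imidazolylthiocarbonate of F1 | `S=C(OC1[C@]2(C)O[C@@H]2C[C@@H](OC(C)=O)[C@@]1(C)[C@@H](OC(=O)/C(C)=C/C)C=C)n1ccnc1`
F3 | step 13 | B-alkyl-9-BBN adduct of 14 (boron on C4) | `[C@@H]1(CC(=O)C(C)C(=O)OCC)C(C)=CC[C@@H](OC(C)=O)[C@@]1(C)[C@@H](OC(=O)/C(C)=C/C)CCB1C2CCCC1CCC2`
F4 | step 13 | primary alcohol (4-OH) | `[C@@H]1(CC(=O)C(C)C(=O)OCC)C(C)=CC[C@@H](OC(C)=O)[C@@]1(C)[C@@H](OC(=O)/C(C)=C/C)CCO`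
F5 | step 13 | primary iodide (4-I) | `[C@@H]1(CC(=O)C(C)C(=O)OCC)C(C)=CC[C@@H](OC(C)=O)[C@@]1(C)[C@@H](OC(=O)/C(C)=C/C)CCI`
F6 | step 13 | enone iodide (13-oxo-11-ene; 4-I) | `[C@@H]1(CC(=O)C(C)C(=O)OCC)C(C)=CC(=O)[C@@H](OC(C)=O)[C@@]1(C)[C@@H](OC(=O)/C(C)=C/C)CCI`
F7 | step 13 | alkylzinc iodide (zinc on C4) | `[C@@H]1(CC(=O)C(C)C(=O)OCC)C(C)=CC(=O)[C@@H](OC(C)=O)[C@@]1(C)[C@@H](OC(=O)/C(C)=C/C)CC[Zn]I`
F8 | step 16 | hydroxy acrylate (Baylis–Hillman adduct of 11; C8 epimers) | `[C@@H]1(CC(O)C(=C)C(=O)OC)C(C)=CC[C@@H](OC(C)=O)[C@@]1(C)[C@@H](OC(=O)/C(C)=C/C)C=C`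
F9 | step 16 | silyl ether of F8 (8-OTBS) | `[C@@H]1(CC(O[Si](C)(C)C(C)(C)C)C(=C)C(=O)OC)C(C)=CC[C@@H](OC(C)=O)[C@@]1(C)[C@@H](OC(=O)/C(C)=C/C)C=C`
F10 | step 16 | enone of F9 (13-oxo-11-ene) | `[C@@H]1(CC(O[Si](C)(C)C(C)(C)C)C(=C)C(=O)OC)C(C)=CC(=O)[C@@H](OC(C)=O)[C@@]1(C)[C@@H](OC(=O)/C(C)=C/C)C=C`
F11 | step 16 | B-alkyl-9-BBN adduct of F10 (boron on C4) | `[C@@H]1(CC(O[Si](C)(C)C(C)(C)C)C(=C)C(=O)OC)C(C)=CC(=O)[C@@H](OC(C)=O)[C@@]1(C)[C@@H](OC(=O)/C(C)=C/C)CCB1C2CCCC1CCC2`
F12 | step 16 | (5Z)-allylic alcohol (7-OH; 8-OTBS acrylate arm) | `[C@@H]1(CC(O[Si](C)(C)C(C)(C)C)C(=C)C(=O)OC)C(C)=CC(=O)[C@@H](OC(C)=O)[C@@]1(C)[C@@H](OC(=O)/C(C)=C/C)CC/C(C)=C\CO`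
F13 | step 16 | (5Z)-enal (C7 aldehyde; 8-OTBS acrylate arm) | `[C@@H]1(CC(O[Si](C)(C)C(C)(C)C)C(=C)C(=O)OC)C(C)=CC(=O)[C@@H](OC(C)=O)[C@@]1(C)[C@@H](OC(=O)/C(C)=C/C)CC/C(C)=C\C=O`
F14 | step 16 | hydroxy acrylate enal (8-OH free) | `[C@@H]1(CC(O)C(=C)C(=O)OC)C(C)=CC(=O)[C@@H](OC(C)=O)[C@@]1(C)[C@@H](OC(=O)/C(C)=C/C)CC/C(C)=C\C=O`
F15 | step 16 | (Z)-2-(bromomethyl)enoate enal | `[C@@H]1(C/C=C(\CBr)C(=O)OC)C(C)=CC(=O)[C@@H](OC(C)=O)[C@@]1(C)[C@@H](OC(=O)/C(C)=C/C)CC/C(C)=C\C=O`
F16 | step 16 | α-methylene lactone (ten-membered ring closed; C8 sp3) | `C/C=C(\C)C(=O)O[C@H]1CC/C(C)=C\[C@H]2OC(=O)C(=C)C2C[C@@H]2C(C)=CC(=O)[C@@H](OC(C)=O)[C@@]12C`
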